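**Retrosynthetic overview**
1. Target 21 ⇐ bis-silyl ether 20 ⇐ allylic alcohol 18 + aryl iodide 19 + CO (carbonylative esterification); C1–OH comes from CBS reduction of dienone 17.
2. Ten-membered (2Z,4E)-dienone 17 ⇐ three-carbon Grob ring expansion of cycloheptanone mesylate 14 (alkenyllithium closes a transient cyclopentenol, then C–C fragmentation).
3. Cycloheptanone aldol 13 ⇐ semipinacol 1,2-shift ring expansion (6→7) of epoxy alcohol 12; this fixes the C2/C1′ relationship that becomes the 4E alkene.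
4. 12 ⇐ (Z,Z)-dienyl iodide 9 (three steps from alkynol 5) + (S)-ketone 4 (asymmetric conjugate borylation of enone 1 sets C9).
5. Ring order: six-membered (bought) → seven (semipinacol) → transient 5/7 bicycle → ten (Grob).

Assumption: 5 and 19 are bought, the QuinoxP* enantiomer is the one that gives boronate 2 as drawn, and ring locants C1–C10 are those of the target (C1 = ester carbon, C9 = tertiary carbinol).

**Step 1**
Reactants: 1 3-methylcyclohex-2-en-1-one
Product: 3 (S)-3-hydroxy-3-methylcyclohexan-1-one, via boronate 2 (not isolated)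
Conditions: B2pin2, CuPF6(MeCN)4 (5 mol%), QuinoxP* (6 mol%), LiOt-Bu (10 mol%), DMSO, rt; then NaBO3·4H2O, THF/H2O, rt
Reagents that add atoms: sodium perborate, [Na+].[Na+].O[B-]1(O)OO[B-](O)(O)OO1 (O of the C–OH); bis(pinacolato)diboron, CC1(C)OB(OC1(C)C)B1OC(C)(C)C(C)(C)O1 (Bpin of 2 only)
Why: Cu(I)–boryl conjugate addition (asymmetric β-borylation) sets the tertiary C–B centre under ligand control, and perborate oxidation replaces B by OH with retention to give the (S)-carbinol that becomes C9.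

**Step 2**
Reactants: 3 (S)-3-hydroxy-3-methylcyclohexan-1-one
Product: 4 (S)-3-methyl-3-[(triethylsilyl)oxy]cyclohexan-1-one
Conditions: TESOTf, 2,6-lutidine, CH2Cl2, −78 → 0 °C
Reagents that add atoms: triethylsilyl triflate, CC[Si](CC)(CC)OS(=O)(=O)C(F)(F)F
Why: Silyl ether protection of the tertiary alcohol blocks retro-aldol and alkoxide chemistry of this β-hydroxy ketone in the later basic steps.

**Step 3**
Reactants: 5 4-methylpent-2-yn-1-ol
Product: 7 (Z)-3-bromo-4-methylpent-2-en-1-ol, via alkenylaluminate 6 (not isolated)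
Conditions: Red-Al, THF, 0 °C → rt; then NBS, −78 → 0 °C
Reagents that add atoms: N-bromosuccinimide, O=C1CCC(=O)N1Br (Red-Al, [Na+].COCCO[AlH2-]OCCOC, supplies Al and its alkoxides in 6 only)
Why: Hydroxyl-directed trans-hydroalumination puts Al on C3 cis to the CH2O group, and bromodealumination with retention gives the Z bromoalkene, which later becomes the 2Z ring alkene.

**Step 4**
Reactants: 7 (Z)-3-bromo-4-methylpent-2-en-1-ol
Product: 8 (Z)-3-bromo-4-methylpent-2-enal
Conditions: MnO2, CH2Cl2, rt, dark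
Reagents that add atoms: none
Why: MnO2 allylic oxidation is neutral and chemoselective, so the Z-β-bromoenal is formed without isomerisation.

**Step 5**
Reactants: 8 (Z)-3-bromo-4-methylpent-2-enal
Product: 9 (2Z,4Z)-5-bromo-2-iodo-6-methylhepta-2,4-diene
Conditions: EtPPh3I, n-BuLi, THF, rt; I2, −78 °C; NaHMDS, −20 °C; then 8, −78 °C → rt
Reagents that add atoms: ethyltriphenylphosphonium iodide, CC[P+](c1ccccc1)(c1ccccc1)c1ccccc1.[I-] (CH3–C unit); iodine, II
Why: Stork–Zhao-type Wittig olefination with the α-iodo ylide gives the trisubstituted vinyl iodide with I cis to the aldehyde-derived carbon, the geometry the later stereospecific 1,2-shift needs.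

**Step 6**
Reactants: 9 (2Z,4Z)-5-bromo-2-iodo-6-methylhepta-2,4-diene; 4 (S)-3-methyl-3-[(triethylsilyl)oxy]cyclohexan-1-one
Product: 11 (1R,3S)-1-[(2Z,4Z)-5-bromo-6-methylhepta-2,4-dien-2-yl]-3-methyl-3-[(triethylsilyl)oxy]cyclohexan-1-ol, via dienyllithium 10 (not isolated)
Conditions: t-BuLi (2.0 equiv), Et2O, −100 °C; then 4, −78 °C; aq NH4Cl
Reagents that add atoms: none
Why: Iodine–lithium exchange is far faster than bromine–lithium exchange and retains geometry, and 1,2-addition of the alkenyllithium to the ketone (equatorial attack) gives the tertiary allylic alcohol, whose C1 configuration is inconsequential because C1 becomes C=O in step 8.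

**Step 7**
Reactants: 11 (1R,3S)-1-[(2Z,4Z)-5-bromo-6-methylhepta-2,4-dien-2-yl]-3-methyl-3-[(triethylsilyl)oxy]cyclohexan-1-ol
Product: 12 (1R,3S)-1-{(2S,3S)-3-[(1Z)-2-bromo-3-methylbut-1-en-1-yl]-2-methyloxiran-2-yl}-3-methyl-3-[(triethylsilyl)oxy]cyclohexan-1-ol
Conditions: VO(acac)2 (5 mol%), t-BuOOH, CH2Cl2, 0 °C → rt
Reagents that add atoms: tert-butyl hydroperoxide, CC(C)(C)OO
Why: Hydroxyl-directed vanadium-catalysed epoxidation reacts only at the allylic alkene, and syn addition to the Z alkene fixes the relative configuration of the two oxirane carbons (the face selectivity is inconsequential).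

**Step 8**
Reactants: 12 (1R,3S)-1-{(2S,3S)-3-[(1Z)-2-bromo-3-methylbut-1-en-1-yl]-2-methyloxiran-2-yl}-3-methyl-3-[(triethylsilyl)oxy]cyclohexan-1-ol
Product: 13 (2R,6S)-2-[(1S,2Z)-3-bromo-1-hydroxy-4-methylpent-2-en-1-yl]-2,6-dimethyl-6-[(triethylsilyl)oxy]cycloheptan-1-one
Conditions: ZnBr2 (1.2 equiv), CH2Cl2, 0 °C
Reagents that add atoms: none
Why: Semipinacol rearrangement of the 2,3-epoxy alcohol opens the tertiary oxirane carbon with anti 1,2-shift of the ring CH2 remote from the C–OSi centre (more electron-rich, less hindered), expanding the ring to the cycloheptanone and giving the α-quaternary aldol with defined C2/C1′ relative configuration by inversion at C2.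

**Step 9**
Reactants: 13 (2R,6S)-2-[(1S,2Z)-3-bromo-1-hydroxy-4-methylpent-2-en-1-yl]-2,6-dimethyl-6-[(triethylsilyl)oxy]cycloheptan-1-one
Product: 14 (1S,2Z)-3-bromo-1-{(1R,4S)-1,4-dimethyl-2-oxo-4-[(triethylsilyl)oxy]cycloheptyl}-4-methylpent-2-en-1-yl methanesulfonate
Conditions: MsCl, Et3N, CH2Cl2, −20 °C; used crude at once
Reagents that add atoms: methanesulfonyl chloride, CS(=O)(=O)Cl
Why: Sulfene-mediated mesylation reaches the hindered secondary allylic alcohol and installs the nucleofuge, and β-elimination is impossible because the α-carbon is quaternary.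

**Step 10**
Reactants: 14 (1S,2Z)-3-bromo-1-{(1R,4S)-1,4-dimethyl-2-oxo-4-[(triethylsilyl)oxy]cycloheptyl}-4-methylpent-2-en-1-yl methanesulfonate
Product: 17 (2Z,4E,9S)-2-isopropyl-5,9-dimethyl-9-[(triethylsilyl)oxy]cyclodeca-2,4-dien-1-one, via alkenyllithium 15 (not isolated), via bicyclic alkoxide 16 (not isolated)
Conditions: t-BuLi (2.1 equiv), THF/Et2O, −100 → 0 °C; aq NH4Cl
Reagents that add atoms: none
Why: Proposed new method: Br–Li exchange gives a Z-alkenyllithium that adds to the neighbouring ketone to close a cis-fused cyclopentenyl alkoxide whose ring-fusion C–C bond is nearly antiperiplanar to the allylic C–OMs bond, so Grob fragmentation expands the seven-membered ring by three carbons to the cyclodeca-2,4-dienone, the 2Z alkene coming from the cyclopentene and the 4E alkene from stereospecific anti fragmentation of the (2R*,1′S*) mesylate; the closest known chemistry is the Barbier cyclisation/Grob fragmentation sequence of iodoalkyl keto mesylates and the base-induced Wharton–Grob fragmentation of 1,3-diol monosulfonates.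

**Step 11**
Reactants: 17 (2Z,4E,9S)-2-isopropyl-5,9-dimethyl-9-[(triethylsilyl)oxy]cyclodeca-2,4-dien-1-one
Product: 18 (1S,2Z,4E,9S)-2-isopropyl-5,9-dimethyl-9-[(triethylsilyl)oxy]cyclodeca-2,4-dien-1-ol
Conditions: (R)-2-methyl-CBS-oxazaborolidine (0.5 equiv), catecholborane, toluene, −78 °C
Reagents that add atoms: none
Why: In this Corey–Bakshi–Shibata reduction the α-branched alkenyl group is the large substituent, so the (R)-catalyst delivers hydride to give the 1S allylic alcohol under reagent control, with 1,2-reduction only at low temperature.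

**Step 12**
Reactants: 18 (1S,2Z,4E,9S)-2-isopropyl-5,9-dimethyl-9-[(triethylsilyl)oxy]cyclodeca-2,4-dien-1-ol; 19 tert-butyl(4-iodophenoxy)dimethylsilane
Product: 20 (1S,2Z,4E,9S)-2-isopropyl-5,9-dimethyl-9-[(triethylsilyl)oxy]cyclodeca-2,4-dien-1-yl 4-[(tert-butyldimethylsilyl)oxy]benzoate
Conditions: CO (1 atm), Pd(OAc)2 (5 mol%), Xantphos (6 mol%), DMAP, Et3N, toluene, 80 °C
Reagents that add atoms: carbon monoxide, [C-]#[O+]
Why: Pd-catalysed alkoxycarbonylation (oxidative addition of the aryl iodide, CO insertion, DMAP-assisted acyl transfer to the secondary alcohol) forms the benzoate with retention at C1, and the tertiary silyl ether is inert.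

**Step 13**
Reactants: 20 (1S,2Z,4E,9S)-2-isopropyl-5,9-dimethyl-9-[(triethylsilyl)oxy]cyclodeca-2,4-dien-1-yl 4-[(tert-butyldimethylsilyl)oxy]benzoate
Product: 21 (1S,2Z,4E,9S)-9-hydroxy-2-isopropyl-5,9-dimethylcyclodeca-2,4-dien-1-yl 4-hydroxybenzoate
Conditions: HF·pyridine, pyridine, THF, 0 °C → rt
Reagents that add atoms: none
Why: Buffered fluoride cleaves both Si–O bonds (global desilylation) without touching the allylic benzoate, the diene or either stereocentre.

**Compound list**
1 | 3-methylcyclohex-2-en-1-one | CC1=CC(=O)CCC1 | starting material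
2 | (R)-3-methyl-3-(4,4,5,5-tetramethyl-1,3,2-dioxaborolan-2-yl)cyclohexan-1-one | O=C1C[C@@](C)(B2OC(C)(C)C(C)(C)O2)CCC1 | intermediate (not isolated)
3 | (S)-3-hydroxy-3-methylcyclohexan-1-one | O=C1C[C@@](C)(O)CCC1 | intermediate
4 | (S)-3-methyl-3-[(triethylsilyl)oxy]cyclohexan-1-one | O=C1C[C@@](C)(O[Si](CC)(CC)CC)CCC1 | intermediate
5 | 4-methylpent-2-yn-1-ol | OCC#CC(C)C | starting material
6 | sodium 3-isopropyl-2,2-bis(2-methoxyethoxy)-2,5-dihydro-1,2-oxaaluminol-2-uide (cyclic alkenylaluminate) | [Na+].CC(C)C1=CCO[Al-]1(OCCOC)OCCOC | intermediate (not isolated)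
7 | (Z)-3-bromo-4-methylpent-2-en-1-ol | OC/C=C(\Br)C(C)C | intermediate
8 | (Z)-3-bromo-4-methylpent-2-enal | O=C/C=C(\Br)C(C)C | intermediate
9 | (2Z,4Z)-5-bromo-2-iodo-6-methylhepta-2,4-diene | C/C(I)=C/C=C(\Br)C(C)C | intermediate
10 | [(2E,4Z)-5-bromo-6-methylhepta-2,4-dien-2-yl]lithium (geometry of 9 retained; descriptor changes because Li ranks below C) | C/C([Li])=C/C=C(\Br)C(C)C | intermediate (not isolated)
11 | (1R,3S)-1-[(2Z,4Z)-5-bromo-6-methylhepta-2,4-dien-2-yl]-3-methyl-3-[(triethylsilyl)oxy]cyclohexan-1-ol (major C1 epimer shown; the 1S epimer reacts alike) | C/C(=C/C=C(\Br)C(C)C)[C@]1(O)C[C@@](C)(O[Si](CC)(CC)CC)CCC1 | intermediate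
12 | (1R,3S)-1-{(2S,3S)-3-[(1Z)-2-bromo-3-methylbut-1-en-1-yl]-2-methyloxiran-2-yl}-3-methyl-3-[(triethylsilyl)oxy]cyclohexan-1-ol (ring carbon and alkenyl group cis on the oxirane; one face isomer shown, the other is carried along) | CC(C)/C(Br)=C/[C@@H]1O[C@]1(C)[C@]2(O)C[C@@](C)(O[Si](CC)(CC)CC)CCC2 | intermediate
13 | (2R,6S)-2-[(1S,2Z)-3-bromo-1-hydroxy-4-methylpent-2-en-1-yl]-2,6-dimethyl-6-[(triethylsilyl)oxy]cycloheptan-1-one (shown with fixed 2R*,1′S* relationship; its (2S,1′R,6S) diastereomer is carried along and converges in step 10) | O=C1C[C@@](C)(O[Si](CC)(CC)CC)CCC[C@]1(C)[C@@H](O)/C=C(\Br)C(C)C | intermediate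
14 | (1S,2Z)-3-bromo-1-{(1R,4S)-1,4-dimethyl-2-oxo-4-[(triethylsilyl)oxy]cycloheptyl}-4-methylpent-2-en-1-yl methanesulfonate | O=C1C[C@@](C)(O[Si](CC)(CC)CC)CCC[C@]1(C)[C@@H](OS(C)(=O)=O)/C=C(\Br)C(C)C | intermediate
15 | 3-lithio analogue of 14 (Li in place of Br, alkene geometry retained) | O=C1C[C@@](C)(O[Si](CC)(CC)CC)CCC[C@]1(C)[C@@H](OS(C)(=O)=O)/C=C(\[Li])C(C)C | intermediate (not isolated)
16 | lithium 3-isopropyl-1-(methanesulfonyloxy)-5,8a-dimethyl-5-[(triethylsilyl)oxy]-1,3a,4,5,6,7,8,8a-octahydroazulen-3a-olate (cis-fused; 3a-O, 8a-CH3 and 1-OMs on one face; 5S) | [Li]O[C@@]12C[C@@](C)(O[Si](CC)(CC)CC)CCC[C@]1(C)[C@@H](OS(C)(=O)=O)C=C2C(C)C | intermediate (not isolated)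
17 | (2Z,4E,9S)-2-isopropyl-5,9-dimethyl-9-[(triethylsilyl)oxy]cyclodeca-2,4-dien-1-one | C/C1=C\C=C(\C(C)C)C(=O)C[C@@](C)(O[Si](CC)(CC)CC)CCC1 | intermediate
18 | (1S,2Z,4E,9S)-2-isopropyl-5,9-dimethyl-9-[(triethylsilyl)oxy]cyclodeca-2,4-dien-1-ol | C/C1=C\C=C(\C(C)C)[C@@H](O)C[C@@](C)(O[Si](CC)(CC)CC)CCC1 | intermediate
19 | tert-butyl(4-iodophenoxy)dimethylsilane | CC(C)(C)[Si](C)(C)Oc1ccc(I)cc1 | starting material
20 | (1S,2Z,4E,9S)-2-isopropyl-5,9-dimethyl-9-[(triethylsilyl)oxy]cyclodeca-2,4-dien-1-yl 4-[(tert-butyldimethylsilyl)oxy]benzoate | C/C1=C\C=C(\C(C)C)[C@@H](OC(=O)c2ccc(O[Si](C)(C)C(C)(C)C)cc2)C[C@@](C)(O[Si](CC)(CC)CC)CCC1 | intermediate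
21 | (1S,2Z,4E,9S)-9-hydroxy-2-isopropyl-5,9-dimethylcyclodeca-2,4-dien-1-yl 4-hydroxybenzoate | C/C1=C\C=C(\C(C)C)[C@@H](OC(=O)c2ccc(O)cc2)C[C@@](C)(O)CCC1 | target

**Totals**
Total steps: 13. Longest linear sequence: 11 (5 → 7 → 8 → 9 → 11 → 12 → 13 → 14 → 17 → 18 → 20 → 21, steps 3–13).

**Three steps most likely to fail**

Step 8 (semipinacol ring expansion). The risks are migration of the other ring CH2 (the one next to the C–OSi carbon) and Lewis-acid opening at the allylic oxirane carbon. The fallback sets out from 4 and comes back at 13. Kinetic enolisation of 4 away from the quaternary centre (LDA, TMSCl) gives the silyl enol ether F1. Ethylidenation (Et2Zn, CH3CHI2) gives the siloxycyclopropane F2. FeCl3 in DMF opens the internal cyclopropane bond to the β-chloro ketone F3, and NaOAc eliminates HCl to give the enone F4; this one-carbon expansion is regiodefined by the enol ether. L-Selectride 1,4-reduction of F4 generates the tetrasubstituted enolate regiospecifically; transmetalation with ClTi(Oi-Pr)3 and aldol addition to enal 8 give 13 after separation from its C1′ epimer.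

Step 10 (proposed new cascade). The risks are attack of t-BuLi at the ketone or the mesyl CH3, a lithium alkoxide that does not fragment, and loss of silanolate from the product on warming. The fallback uses known chemistry, sets out from 13 and comes back at 17. Treating 13 with t-BuLi (3.1 equiv, −100 °C; alkoxide formation, Br–Li exchange, anionic cyclisation) gives the cis-fused cyclopentene-1,3-diol F5. Selective mesylation of its secondary allylic hydroxyl (MsCl, Et3N) gives the monomesylate F6. Classical base-induced Grob fragmentation of F6 (KOt-Bu, t-BuOH/THF) gives 17.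

Step 12 (carbonylative esterification). The risks are slow acyl transfer to the hindered alcohol and Pd(0) ionisation of the dienyl ester product. The fallback sets out from 19 (with 18) and comes back at 20. Iodine–magnesium exchange of 19 (i-PrMgCl·LiCl) and quenching with CO2 give 4-[(tert-butyldimethylsilyl)oxy]benzoic acid F7. Steglich esterification of 18 with F7 (DCC, DMAP, CH2Cl2) gives 20 without any Pd(0).

**Further compounds**
F1 | step 8 | triethyl{[(1S)-1-methyl-3-[(trimethylsilyl)oxy]cyclohex-3-en-1-yl]oxy}silane | C[Si](C)(C)OC1=CCC[C@](C)(O[Si](CC)(CC)CC)C1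
F2 | step 8 | triethyl{[(3S)-3,7-dimethyl-1-[(trimethylsilyl)oxy]bicyclo[4.1.0]heptan-3-yl]oxy}silane (cyclopropane diastereomers) | C[Si](C)(C)OC12C[C@@](C)(O[Si](CC)(CC)CC)CCC1C2C
F3 | step 8 | (6S)-3-chloro-2,6-dimethyl-6-[(triethylsilyl)oxy]cycloheptan-1-one | CC1C(Cl)CC[C@](C)(O[Si](CC)(CC)CC)CC1=O
F4 | step 8 | (6S)-2,6-dimethyl-6-[(triethylsilyl)oxy]cyclohept-2-en-1-one | CC1=CCC[C@](C)(O[Si](CC)(CC)CC)CC1=O
F5 | step 10 | (5S)-3-isopropyl-5,8a-dimethyl-5-[(triethylsilyl)oxy]-1,3a,4,5,6,7,8,8a-octahydroazulene-1,3a-diol (cis-fused; 1-OH, 3a-OH and 8a-CH3 on one face) | O[C@@]12C[C@@](C)(O[Si](CC)(CC)CC)CCC[C@]1(C)[C@@H](O)C=C2C(C)C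
F6 | step 10 | (5S)-3a-hydroxy-3-isopropyl-5,8a-dimethyl-5-[(triethylsilyl)oxy]-1,3a,4,5,6,7,8,8a-octahydroazulen-1-yl methanesulfonate (same relative configuration as F5) | O[C@@]12C[C@@](C)(O[Si](CC)(CC)CC)CCC[C@]1(C)[C@@H](OS(C)(=O)=O)C=C2C(C)C
F7 | step 12 | 4-[(tert-butyldimethylsilyl)oxy]benzoic acid | CC(C)(C)[Si](C)(C)Oc1ccc(C(=O)O)cc1
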